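One run cannot tell you whether the enzyme X fades with the clock or with the D around it, but two runs at different D can.

| flask | D | X | remark | time |
|---|---|---|---|---|
| north | 0.10 M | 0.0016 mol% | run made earlier |  |
| south-west | 0.050 M | 0.0016 mol% | run made earlier |  |
| east | 0.075 M | 0.0016 mol% | run made earlier |  |
| larch | 0.10 M | 0.0016 mol% | one stirred flow tank at steady state, fed with the mixture as stated, mean residence time 20 h |  |
| birch | 0.10 M | 0.0016 mol% | a closed flask charged with all of it at once and left for 20 h | 20 h |
| elm | 0.10 M (fed, over 16.0 h) | 0.0016 mol% | a stirred flask in which D is dosed at a steady rate over 16.0 h without added volume, worked up at 20 h | 20 h |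

- north (time / h: Q / %): 1.50: 7.3; 3.00: 13.1; 5.00: 18.6; 6.00: 20.6; 8.00: 23.5; 10.0: 25.9; 12.0: 28.2
- south-west (time / h: Q / %): 1.50: 7.1; 3.00: 12.9; 5.00: 18.1; 6.00: 21.3; 8.00: 25.6; 10.0: 29.8; 12.0: 33.2
- east (time / h: Q / %): 0.667: 3.5; 2.00: 9.5; 3.00: 13.3; 5.00: 19.1; 8.00: 25.7; 10.0: 29.1; 12.0: 31.2

(readings scatter by 0.3 percentage points)

- the stated concentrations are those of everything mixed, before any reaction; amounts are the same in each set-up
- the earlier runs were read with a standard deviation of 0.3 percentage points
- the feed brings no volume worth counting
- the earlier runs were made in a closed, stirred flask

- the set-up with the highest amount of Q at the outlet or at the end, in percent of the D put in ("none" if the first two lie within 2 percentage points) (larch / birch / elm / none)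
- amount of Q at the outlet or at the end, in percent of the D put in, larch
- amount of Q at the outlet or at the end, in percent of the D put in, birch
- amount of Q at the outlet or at the end, in percent of the D put in, elm

At 3.00 h the north, south-west and east runs stand at 13.1%, 12.9% and 13.3%, so I take the north figure as one early rate, 0.0437 /h as a share of the charge. Later the runs part: from 8.00 h to 12.0 h the south-west run gains 7.6 percentage points, more than the 4.7 points of the north run. The logarithmic fall of the rate between those stretches, per hour and per molar of D charged, is my fading constant, 1.92 /M/h, read from the south-west run. The north run reads 1.54 /M/h. As my own estimate, I take the fade rate as this constant times D, and the yield as the early rate times the fraction of enzyme lost by then, over the fade rate.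

Carrying the north run forward at its own fade, I get 32.2% for birch. For the tank larch, assuming that its D stands near the east concentration, I get 22.5%.

In elm, a semi-batch flask, the feed of 0.0625 /h beats the early rate, so D builds. Unfaded enzyme would leave a peak of 0.0301 M, and I take half of that as the mean. That peak is the weak link, since it ignores fading. Reforged with the faded yield at the end of the feed, my estimated peak is 0.0441 M, higher than the first, and with half of it as the mean I get 59.0% for elm.

The forecast differs: 25.5% for larch, 34.5% for birch, 29% for elm, best birch, holding that “early D is scarce while the enzyme is at its best”.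

The flasks give 36.2% for larch, 33.5% for birch and 49.1% for elm, so elm is best.

    D + X ⇌ Z (K = 31.0 /M, k = 4.70 × 10⁶ /M/h)
    Z ⇌ X + Q (K = 0.840 M, k = 5200 /h)
    D + Z → G (k = 3.30 /M/h)
    D ⇌ E (K = 1.40, k = 0.0590 /h)

D in elm peaked at 0.0409 M. Reckoned with D at that peak for the whole 20 h, the fading constant gives 44.1%, less than the 49.1% of elm.

For a neighbour of birch charged with 0.060 M of D, the same reckoning with D taken at that charge throughout gives 34.1%. That neighbour flask gives 42.3%.

The readings are simulated for substances that don't exist.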